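The cuts, in retrosynthetic order, are:
- the phenol O–CH3 and indole N–SO2Ph bonds;
- C4'–NH2 and both pyrimidine C–Br bonds, back to a 2,4-dimethoxypyrimidine (masked uracil), then C5–C6 of the indole benzene ring;
- C4=C5 (ester methylenation), C6=C7 (dibromoolefination), C7–C7a (formylation), the pyrrole ring (TosMIC [3+2]) and the pyrimidine C5'–vinyl bond (Heck).

Enabling feature: in the six-membered ring of the indole (C3a, C4, C5, C6, C7, C7a) the oxygen on C4 and the bromine on C6 are meta to each other. C4=C5 can therefore arrive as a methyl enol ether on pyrrole carbon C3a and C6=C7 as a 1,1-dibromoalkene on pyrrole carbon C7a; with the C3a=C7a bond they form a hexatriene, and the second bromine is the leaving group that aromatises the closed ring.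
Forward order of rings: pyrimidine (purchased), pyrrole (step 2), benzene ring (step 7). The route is linear, and the pyrimidine is refunctionalised only after the indole exists.
Stereochemistry: the target has no stereocentre and no stereogenic double bond. The only stereo-element on the way, the E-acrylate from the Heck step, disappears when the pyrrole forms.

Key step: step 7

Remark: primed locants refer to the pyrimidine ring, and indole numbering (N1 to C7a) is used for the pyrrole carbons wherever ring formation is discussed. The four numbered starting materials are taken to be catalogue chemicals.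

Step 1
Reactants: 1 5-iodo-2,4-dimethoxypyrimidine; 2 methyl acrylate
Product: 3 methyl (E)-3-(2,4-dimethoxypyrimidin-5-yl)acrylate
Conditions: Pd(OAc)2 (5 mol %), P(o-tol)3 (10 mol %), Et3N, DMF, 90 °C
Reagents that add atoms: none
Why: Mizoroki–Heck coupling of a 5-iodopyrimidine with an acrylate is standard for 5-iodouracil derivatives, and syn insertion followed by syn β-hydride elimination should give the E-alkene only.

Step 2
Reactants: 3 methyl (E)-3-(2,4-dimethoxypyrimidin-5-yl)acrylate; 4 tosylmethyl isocyanide (TosMIC)
Product: 5 methyl 4-(2,4-dimethoxypyrimidin-5-yl)-1H-pyrrole-3-carboxylate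
Conditions: KOt-Bu (2 equiv), THF, 0 °C to rt
Reagents that add atoms: none
Why: In the van Leusen pyrrole synthesis the TosMIC anion adds to the β-carbon of the acrylate, the ester enolate closes onto the isocyanide carbon, and loss of sulfinate with tautomerisation should give the 3,4-disubstituted pyrrole with ester and pyrimidine on neighbouring carbons and both α-positions free.

Step 3
Reactants: 5 methyl 4-(2,4-dimethoxypyrimidin-5-yl)-1H-pyrrole-3-carboxylate
Product: 6 methyl 4-(2,4-dimethoxypyrimidin-5-yl)-1-(phenylsulfonyl)pyrrole-3-carboxylate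
Conditions: NaH, PhSO2Cl, THF, 0 °C to rt
Reagents that add atoms: benzenesulfonyl chloride, O=S(=O)(Cl)c1ccccc1
Why: N-Sulfonylation of the pyrrolide anion is routine, and benzenesulfonyl is chosen because it acidifies the α-C–H bonds for step 4, weakens the pyrrole aromaticity for step 7, outlasts hot aqueous HCl and POBr3 in steps 8 and 9 and still leaves with fluoride in step 11.

Step 4
Reactants: 6 methyl 4-(2,4-dimethoxypyrimidin-5-yl)-1-(phenylsulfonyl)pyrrole-3-carboxylate
Product: 8 methyl 4-(2,4-dimethoxypyrimidin-5-yl)-2-formyl-1-(phenylsulfonyl)pyrrole-3-carboxylate, via C2-magnesiated pyrrole 7 (not isolated)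
Conditions: TMPMgCl·LiCl (1.3 equiv), THF, −25 °C; DMF, −25 °C to rt; sat. aq. NH4Cl
Reagents that add atoms: N,N-dimethylformamide, CN(C)C=O; TMPMgCl·LiCl, CC1(C)CCCC(C)(C)N1[Mg]Cl.[Li+].[Cl-] (supplies the MgCl of 7 only)
Why: In this directed ortho-magnesiation and DMF formylation the C2–H lies between the sulfonylated nitrogen and the chelating ester, so it should be the most acidic and best-coordinated site, whereas C5–H and pyrimidine C6'–H each have one activating neighbour and the hindered amide base tolerates the ester at low temperature.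

Step 5
Reactants: 8 methyl 4-(2,4-dimethoxypyrimidin-5-yl)-2-formyl-1-(phenylsulfonyl)pyrrole-3-carboxylate; 9 carbon tetrabromide
Product: 10 methyl 2-(2,2-dibromovinyl)-4-(2,4-dimethoxypyrimidin-5-yl)-1-(phenylsulfonyl)pyrrole-3-carboxylate
Conditions: CBr4 (2 equiv), PPh3 (4 equiv), CH2Cl2, 0 °C
Reagents that add atoms: none
Why: In the Ramirez dibromoolefination (first half of the Corey–Fuchs sequence) Ph3P=CBr2 made in situ should react in Wittig fashion with the aldehyde alone, since ester, sulfonamide and pyrimidine ethers are inert to it at 0 °C.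

Step 6
Reactants: 10 methyl 2-(2,2-dibromovinyl)-4-(2,4-dimethoxypyrimidin-5-yl)-1-(phenylsulfonyl)pyrrole-3-carboxylate
Product: 11 5-[5-(2,2-dibromovinyl)-4-(1-methoxyvinyl)-1-(phenylsulfonyl)pyrrol-3-yl]-2,4-dimethoxypyrimidine
Conditions: Cp2TiMe2 (3 equiv), toluene, 75 °C, dark; filtration through basic alumina
Reagents that add atoms: dimethyltitanocene Cp2TiMe2, C[Ti+2]C.[CH-]1C=CC=C1.[CH-]1C=CC=C1
Why: In the Petasis methylenation Cp2TiMe2 loses methane to give Cp2Ti=CH2, which turns aryl esters into 1-methoxyvinyl arenes through an oxatitanacyclobutane under non-acidic, non-reducing conditions that should spare the trisubstituted dibromoalkene and the sulfonamide and stay well below the temperature of ring closure.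

Step 7
Reactants: 11 5-[5-(2,2-dibromovinyl)-4-(1-methoxyvinyl)-1-(phenylsulfonyl)pyrrol-3-yl]-2,4-dimethoxypyrimidine
Product: 13 6-bromo-3-(2,4-dimethoxypyrimidin-5-yl)-4-methoxy-1-(phenylsulfonyl)indole, via 6,6-dibromo-5,6-dihydroindole 12 (not isolated)
Conditions: K2CO3 (powdered, anhydrous, 3 equiv), 1,2-dichlorobenzene (0.02 M, degassed), 180 °C, argon
Reagents that add atoms: none
Why: Proposed new method: on heating, the 1-methoxyvinyl group, the pyrrole C3a=C7a bond and the dibromovinyl group of 11 act as one 1,3,5-hexatriene and should undergo a thermally allowed, disrotatory six-electron electrocyclisation that joins the =CH2 terminus (C5) to the CBr2 terminus (C6) and closes the six-membered carbocycle as dihydroindole 12. In 12 a CH2 group stands next to a CBr2 carbon that is allylic and vinylogously linked to nitrogen, so one bromide should leave at once while the carbonate takes up the proton; this loss of HBr regenerates the pyrrole sextet, completes the benzene ring and pulls the unfavourable pericyclic equilibrium forward. The closest known reaction type is the thermal electrocyclisation of 2,3-divinylpyrroles and 2,3-divinylindoles to indoles and carbazoles, together with the eliminative aromatisation of cyclohexadienes that carry a leaving group; what has not been shown is a gem-dibromo terminus on such a pyrrole triene, where one bromine must turn inward in the transition state and raises the barrier. No stereocentre is formed, since C5 of 12 is a CH2 and C6 carries two identical bromines. The selectivity required is positional and is fixed by connectivity: the methoxy group sits on the carbon bound to C3a and so ends on C4, and the bromine that remains after elimination sits on C6, meta to it. The substrate helps through the benzenesulfonyl group, which withdraws nitrogen lone-pair density so that less aromatic stabilisation is sacrificed and whose bulk turns the CBr2 end towards the enol ether, and the solid base removes HBr before it can hydrolyse the enol ether or dealkylate the pyrimidine ethers.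

Step 8
Reactants: 13 6-bromo-3-(2,4-dimethoxypyrimidin-5-yl)-4-methoxy-1-(phenylsulfonyl)indole
Product: 14 5-[6-bromo-4-methoxy-1-(phenylsulfonyl)indol-3-yl]pyrimidine-2,4(1H,3H)-dione
Conditions: 6 M aq. HCl, 1,4-dioxane, 90 °C
Reagents that add atoms: water, O
Why: Acid hydrolysis of the two lactim ethers is the standard unmasking of 2,4-dimethoxypyrimidines to uracils, in which the protonated ring adds water at C2' and C4' and expels methanol, while the aryl methyl ether, the aryl bromide and the sulfonamide are stable to aqueous HCl.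

Step 9
Reactants: 14 5-[6-bromo-4-methoxy-1-(phenylsulfonyl)indol-3-yl]pyrimidine-2,4(1H,3H)-dione
Product: 15 6-bromo-3-(2,4-dibromopyrimidin-5-yl)-4-methoxy-1-(phenylsulfonyl)indole
Conditions: POBr3 (5 equiv), PhNEt2, toluene, 105 °C
Reagents that add atoms: phosphorus oxybromide POBr3, O=P(Br)(Br)Br
Why: Deoxybromination through O-phosphorylation of the uracil and addition–elimination by bromide is the usual way to 2,4-dibromopyrimidines, with the amine base keeping free HBr low so that the aryl methyl ether holds and the sulfonyl group shielding the indole.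

Step 10
Reactants: 15 6-bromo-3-(2,4-dibromopyrimidin-5-yl)-4-methoxy-1-(phenylsulfonyl)indole
Product: 16 2-bromo-5-[6-bromo-4-methoxy-1-(phenylsulfonyl)indol-3-yl]pyrimidin-4-amine
Conditions: NH3 (2 M in i-PrOH), THF, sealed tube, rt to 40 °C
Reagents that add atoms: ammonia, N
Why: In nucleophilic aromatic substitution of 2,4-dihalopyrimidines C4' is attacked ahead of C2' because its Meisenheimer adduct spreads the charge over both ring nitrogens in para-quinoid fashion, and the amino group once installed deactivates the ring so that the C2' bromide and the aryl bromide should stay.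

Step 11
Reactants: 16 2-bromo-5-[6-bromo-4-methoxy-1-(phenylsulfonyl)indol-3-yl]pyrimidin-4-amine
Product: 17 2-bromo-5-(6-bromo-4-methoxy-1H-indol-3-yl)pyrimidin-4-amine
Conditions: Bu4NF (1 M in THF, 3 equiv), THF, 50 °C
Reagents that add atoms: none
Why: In this fluoride-induced N-desulfonylation of an N-arylsulfonylindole, fluoride attacks sulfur and expels an indolide that the 3-pyrimidinyl and 6-bromo groups make a good leaving group, under conditions too mild for substitution at the amino-deactivated 2-bromopyrimidine.

Step 12
Reactants: 17 2-bromo-5-(6-bromo-4-methoxy-1H-indol-3-yl)pyrimidin-4-amine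
Product: 18 3-(4-amino-2-bromopyrimidin-5-yl)-6-bromo-1H-indol-4-ol (CNP0233484.0)
Conditions: BBr3 (6 equiv), CH2Cl2, −78 °C to rt; then H2O, adjusted to pH 7
Reagents that add atoms: none
Why: In this Lewis-acid aryl methyl ether cleavage, BBr3 (in excess to saturate the basic nitrogens) activates the ether oxygen, bromide removes the methyl group and hydrolysis frees the phenol, and since bromide is the only halide present no halogen scrambling at C2' can occur.

Compound list
1 | 5-iodo-2,4-dimethoxypyrimidine | COc1ncc(I)c(OC)n1 | starting material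
2 | methyl acrylate | C=CC(=O)OC | starting material
3 | methyl (E)-3-(2,4-dimethoxypyrimidin-5-yl)acrylate | COC(=O)/C=C/c1cnc(OC)nc1OC | intermediate
4 | tosylmethyl isocyanide (TosMIC) | Cc1ccc(cc1)S(=O)(=O)C[N+]#[C-] | starting material
5 | methyl 4-(2,4-dimethoxypyrimidin-5-yl)-1H-pyrrole-3-carboxylate | COC(=O)c1c[nH]cc1-c1cnc(OC)nc1OC | intermediate
6 | methyl 4-(2,4-dimethoxypyrimidin-5-yl)-1-(phenylsulfonyl)pyrrole-3-carboxylate | COC(=O)c1cn(S(=O)(=O)c2ccccc2)cc1-c1cnc(OC)nc1OC | intermediate
7 | [3-(methoxycarbonyl)-4-(2,4-dimethoxypyrimidin-5-yl)-1-(phenylsulfonyl)pyrrol-2-yl]magnesium chloride (not isolated) | COC(=O)c1c([Mg]Cl)n(S(=O)(=O)c2ccccc2)cc1-c1cnc(OC)nc1OC | intermediate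
8 | methyl 4-(2,4-dimethoxypyrimidin-5-yl)-2-formyl-1-(phenylsulfonyl)pyrrole-3-carboxylate | COC(=O)c1c(C=O)n(S(=O)(=O)c2ccccc2)cc1-c1cnc(OC)nc1OC | intermediate
9 | carbon tetrabromide | BrC(Br)(Br)Br | starting material
10 | methyl 2-(2,2-dibromovinyl)-4-(2,4-dimethoxypyrimidin-5-yl)-1-(phenylsulfonyl)pyrrole-3-carboxylate | COC(=O)c1c(C=C(Br)Br)n(S(=O)(=O)c2ccccc2)cc1-c1cnc(OC)nc1OC | intermediate
11 | 5-[5-(2,2-dibromovinyl)-4-(1-methoxyvinyl)-1-(phenylsulfonyl)pyrrol-3-yl]-2,4-dimethoxypyrimidine | C=C(OC)c1c(C=C(Br)Br)n(S(=O)(=O)c2ccccc2)cc1-c1cnc(OC)nc1OC | intermediate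
12 | 6,6-dibromo-3-(2,4-dimethoxypyrimidin-5-yl)-4-methoxy-1-(phenylsulfonyl)-5,6-dihydro-1H-indole (not isolated) | COC1=C2C(=CC(Br)(Br)C1)N(S(=O)(=O)c1ccccc1)C=C2c1cnc(OC)nc1OC | intermediate
13 | 6-bromo-3-(2,4-dimethoxypyrimidin-5-yl)-4-methoxy-1-(phenylsulfonyl)indole | COc1cc(Br)cc2c1c(-c1cnc(OC)nc1OC)cn2S(=O)(=O)c1ccccc1 | intermediate
14 | 5-[6-bromo-4-methoxy-1-(phenylsulfonyl)indol-3-yl]pyrimidine-2,4(1H,3H)-dione | COc1cc(Br)cc2c1c(-c1c[nH]c(=O)[nH]c1=O)cn2S(=O)(=O)c1ccccc1 | intermediate
15 | 6-bromo-3-(2,4-dibromopyrimidin-5-yl)-4-methoxy-1-(phenylsulfonyl)indole | COc1cc(Br)cc2c1c(-c1cnc(Br)nc1Br)cn2S(=O)(=O)c1ccccc1 | intermediate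
16 | 2-bromo-5-[6-bromo-4-methoxy-1-(phenylsulfonyl)indol-3-yl]pyrimidin-4-amine | COc1cc(Br)cc2c1c(-c1cnc(Br)nc1N)cn2S(=O)(=O)c1ccccc1 | intermediate
17 | 2-bromo-5-(6-bromo-4-methoxy-1H-indol-3-yl)pyrimidin-4-amine | COc1cc(Br)cc2[nH]cc(-c3cnc(Br)nc3N)c12 | intermediate
18 | 3-(4-amino-2-bromopyrimidin-5-yl)-6-bromo-1H-indol-4-ol | Nc1nc(Br)ncc1-c1c[nH]c2cc(Br)cc(O)c12 | target

Total step count: 12. Longest linear sequence: 12 steps (1 to 18).

Steps most likely to fail

**Step 7.**
- Risk: ring closure may be too slow, because one bromine has to rotate inward over the triene. Base-induced loss of HBr from the dibromoalkene, thermal O-to-N methyl migration on the pyrimidine or breakdown of the enol ether could then take over.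
- Fallback: known chemistry throughout, giving up ring construction in favour of cross-coupling onto a ready-made benzene ring. It sets out from 1.
- Boronic acid partner: iodine–magnesium exchange with i-PrMgCl·LiCl in THF at −20 °C, trapping with B(Oi-Pr)3 and mild acidic work-up would give (2,4-dimethoxypyrimidin-5-yl)boronic acid F1.
- Indole partner: purchased 6-bromo-4-methoxy-1H-indole F2 would be iodinated at C3 with N-iodosuccinimide in DMF to 6-bromo-3-iodo-4-methoxy-1H-indole F3. Sulfonylation (NaH, PhSO2Cl, THF) would then give 6-bromo-3-iodo-4-methoxy-1-(phenylsulfonyl)indole F4.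
- Return: Suzuki–Miyaura coupling of F1 with F4 (Pd(PPh3)4, aq. Na2CO3, DME, 70 °C) should take place at the C–I bond ahead of the C–Br bond, and comes back to the route at 13.

**Step 4.**
- Risk: poor site selectivity of the deprotonation (competition from pyrrole C5–H, pyrimidine C6'–H or the ortho positions of the sulfonyl arene), or attack of the organomagnesium on the ester of a second molecule.
- Fallback: C–H deprotonation is replaced by halogen–metal exchange. It sets out from 5.
- N-Bromosuccinimide (2 equiv, THF, −78 to 0 °C) would brominate both free α-positions to give methyl 2,5-dibromo-4-(2,4-dimethoxypyrimidin-5-yl)-1H-pyrrole-3-carboxylate F5.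
- NaH and PhSO2Cl would give methyl 2,5-dibromo-4-(2,4-dimethoxypyrimidin-5-yl)-1-(phenylsulfonyl)pyrrole-3-carboxylate F6.
- i-PrMgCl·LiCl at −40 °C should exchange the C2 bromine, which the neighbouring chelating ester activates. DMF would then give methyl 5-bromo-4-(2,4-dimethoxypyrimidin-5-yl)-2-formyl-1-(phenylsulfonyl)pyrrole-3-carboxylate F7.
- Return: catalytic hydrodebromination (Pd(PPh3)4, HCO2Na, DMF, 80 °C) removes the remaining C5 bromine and comes back to the route at 8.

**Step 9.**
- Risk: cleavage of the aryl methyl ether by HBr at the temperature the bromination needs, followed by phosphorylation of the freed phenol, or an incomplete second bromination caused by poor solubility of the uracil.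
- Fallback: chlorine is carried instead and exchanged late. It sets out from 14.
- POCl3 with PhNEt2 at reflux would give 6-bromo-3-(2,4-dichloropyrimidin-5-yl)-4-methoxy-1-(phenylsulfonyl)indole F8 under conditions that do not cleave aryl methyl ethers.
- NH3 in i-PrOH/THF would give 2-chloro-5-[6-bromo-4-methoxy-1-(phenylsulfonyl)indol-3-yl]pyrimidin-4-amine F9.
- Return: silyl-mediated halogen exchange with Me3SiBr in propionitrile at 90 °C, a reaction known for 2-chloropyrimidines and 2-chloropyridines, comes back to the route at 16.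

Further compounds
F1 | step 7 | (2,4-dimethoxypyrimidin-5-yl)boronic acid | COc1ncc(B(O)O)c(OC)n1
F2 | step 7 | 6-bromo-4-methoxy-1H-indole (purchased) | COc1cc(Br)cc2[nH]ccc12
F3 | step 7 | 6-bromo-3-iodo-4-methoxy-1H-indole | COc1cc(Br)cc2[nH]cc(I)c12
F4 | step 7 | 6-bromo-3-iodo-4-methoxy-1-(phenylsulfonyl)indole | COc1cc(Br)cc2c1c(I)cn2S(=O)(=O)c1ccccc1
F5 | step 4 | methyl 2,5-dibromo-4-(2,4-dimethoxypyrimidin-5-yl)-1H-pyrrole-3-carboxylate | COC(=O)c1c(Br)[nH]c(Br)c1-c1cnc(OC)nc1OC
F6 | step 4 | methyl 2,5-dibromo-4-(2,4-dimethoxypyrimidin-5-yl)-1-(phenylsulfonyl)pyrrole-3-carboxylate | COC(=O)c1c(Br)n(S(=O)(=O)c2ccccc2)c(Br)c1-c1cnc(OC)nc1OC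
F7 | step 4 | methyl 5-bromo-4-(2,4-dimethoxypyrimidin-5-yl)-2-formyl-1-(phenylsulfonyl)pyrrole-3-carboxylate | COC(=O)c1c(C=O)n(S(=O)(=O)c2ccccc2)c(Br)c1-c1cnc(OC)nc1OC
F8 | step 9 | 6-bromo-3-(2,4-dichloropyrimidin-5-yl)-4-methoxy-1-(phenylsulfonyl)indole | COc1cc(Br)cc2c1c(-c1cnc(Cl)nc1Cl)cn2S(=O)(=O)c1ccccc1
F9 | step 9 | 2-chloro-5-[6-bromo-4-methoxy-1-(phenylsulfonyl)indol-3-yl]pyrimidin-4-amine | COc1cc(Br)cc2c1c(-c1cnc(Cl)nc1N)cn2S(=O)(=O)c1ccccc1
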